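**Strategy.** The whole plan rests on disconnecting the C2–C3 bond of the dihydrofuran ring. C3 is a secondary benzylic carbinol carbon on C3a, next to C7a which carries the ring oxygen O1, and the three-carbon group on C2 can be traced back to an acetyl group; the bond can therefore be made by adding the O1-bearing α-carbon of an aryl acetonyl ether to the formyl group on the same arene. One D-proline enamine aldol closes the five-membered ring O1–C2–C3–C3a–C7a and sets both ring stereocentres (cis) in a single operation. Its precursor is a 2-(2-oxopropoxy)benzaldehyde that already carries the (R)-configured, silyl-protected 1-hydroxyethyl group para to the ether oxygen.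

Key step: step 6

Remark: the choice of D-proline assumes the usual enamine transition-state model (E-enamine with the aryloxy group trans to nitrogen, aldehyde bound on the face of the carboxylic acid). The aldol product 11 is (2R,3S) by the CIP rules and has the same spatial arrangement as the (2S,3S) ring of the target; the C2 label changes only because an acetyl carbon outranks C3 whereas an alkenyl carbon does not.

**Route**

Step 1
Reactants: 1 5-acetyl-2-hydroxybenzaldehyde (5-acetylsalicylaldehyde); 2 3-chloro-2-methylprop-1-ene (methallyl chloride)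
Product: 3 5-acetyl-2-[(2-methylprop-2-en-1-yl)oxy]benzaldehyde
Conditions: K2CO3, KI (cat.), DMF, 60 °C
Reagents that add atoms: none
Why: Williamson ether synthesis, in which the phenol (acidified by the para-acetyl and ortho-formyl groups) is deprotonated by carbonate and alkylated at oxygen by the allylic chloride under iodide catalysis; no stereocenter is involved.

Step 2
Reactants: 3 5-acetyl-2-[(2-methylprop-2-en-1-yl)oxy]benzaldehyde
Product: 4 1-{3-(dimethoxymethyl)-4-[(2-methylprop-2-en-1-yl)oxy]phenyl}ethan-1-one
Conditions: HC(OMe)3, PPTS (cat.), MeOH, 0 °C to rt; Et3N quench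
Reagents that add atoms: trimethyl orthoformate, COC(OC)OC; methanol, CO
Why: Acid-catalysed acetalization with an orthoformate as water scavenger should be chemoselective for the aldehyde, because the para-alkoxy aryl methyl ketone is far less electrophilic and more hindered; the formyl group is thereby masked before the ketone reduction.

Step 3
Reactants: 4 1-{3-(dimethoxymethyl)-4-[(2-methylprop-2-en-1-yl)oxy]phenyl}ethan-1-one
Product: 5 (1R)-1-{3-(dimethoxymethyl)-4-[(2-methylprop-2-en-1-yl)oxy]phenyl}ethan-1-ol
Conditions: RuCl(p-cymene)[(R,R)-TsDPEN] (1 mol%), HCO2H/Et3N (1:2 molar), MeCN, 40 °C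
Reagents that add atoms: none
Why: Noyori-type asymmetric transfer hydrogenation, in which RuH(p-cymene)[(R,R)-TsDPEN] delivers hydride to the Si face of the aryl methyl ketone through its six-membered outer-sphere transition state and should set the (R) carbinol stereocenter with high selectivity, while the isolated alkene and (in the amine-rich medium) the acetal are left alone.

Step 4
Reactants: 5 (1R)-1-{3-(dimethoxymethyl)-4-[(2-methylprop-2-en-1-yl)oxy]phenyl}ethan-1-ol
Product: 6 tert-butyl{(1R)-1-[3-(dimethoxymethyl)-4-[(2-methylprop-2-en-1-yl)oxy]phenyl]ethoxy}dimethylsilane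
Conditions: TBSCl, imidazole, DMF, rt
Reagents that add atoms: tert-butyldimethylsilyl chloride (TBSCl), CC(C)(C)[Si](C)(C)Cl
Why: Standard imidazole-promoted O-silylation of the secondary benzylic alcohol gives an ether that tolerates ozone, enamine catalysis and titanium methylenation, and the C–O bond of the stereocenter is not touched.

Step 5
Reactants: 6 tert-butyl{(1R)-1-[3-(dimethoxymethyl)-4-[(2-methylprop-2-en-1-yl)oxy]phenyl]ethoxy}dimethylsilane
Product: 9 5-[(1R)-1-{[tert-butyl(dimethyl)silyl]oxy}ethyl]-2-(2-oxopropoxy)benzaldehyde, via ozonide 7 (not isolated), via keto acetal 8 (not isolated)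
Conditions: O3, CH2Cl2, −78 °C; PPh3, −78 °C to rt; then PPTS (cat.), acetone/H2O, rt
Reagents that add atoms: ozone, [O-][O+]=O; water, O
Why: Ozonolysis (Criegee mechanism) cleaves the only C=C bond and phosphine reduction of ozonide 7 unveils the methyl ketone; the ortho-alkoxybenzaldehyde dimethyl acetal of 8 is then hydrolysed with a buffered weak acid that leaves the benzylic silyl ether intact, and the whole sequence stays free of base so that the keto aldehyde cannot undergo Rap–Stoermer-type condensation to a benzofuran.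

Step 6
Reactants: 9 5-[(1R)-1-{[tert-butyl(dimethyl)silyl]oxy}ethyl]-2-(2-oxopropoxy)benzaldehyde
Product: 11 1-[(2R,3S)-5-[(1R)-1-{[tert-butyl(dimethyl)silyl]oxy}ethyl]-3-hydroxy-2,3-dihydro-1-benzofuran-2-yl]ethan-1-one (cis), via enamine 10 (not isolated)
Conditions: D-proline (30 mol%), DMSO, rt
Reagents that add atoms: none
Why: D-proline condenses with the methyl ketone to the E-enamine 10 on the oxygen-bearing methylene side (as hydroxy- and alkoxyacetones do), the enamine carbon adds to the ortho formyl group while the carboxylic acid hydrogen-bonds the aldehyde oxygen, and hydrolysis of the resulting iminium ion releases 11 and the catalyst. The closest known reaction type is the proline-catalysed intramolecular enolexo aldol reaction (Hajos–Parrish type), which is established for 2-(2-oxoalkoxy)aryl carbonyl compounds and gives cis-2-acyl-2,3-dihydrobenzofuran-3-ols. The ring O1–C2–C3–C3a–C7a closes in the 5-(enolexo)-exo-trig mode, and closure through the methyl-side enamine would need a seven-membered ring and should not compete. C2 is set by the catalyst, the aldehyde being held on the enamine face that carries the carboxylic acid, and C3 is set relative to C2 by the hydrogen-bonded closed transition state, which puts the acyl group and the new hydroxyl group on the same face of the flat five-membered ring; with D-proline this should give the cis (2R,3S) isomer. The step needs regioselective enamine formation, catalyst control of the facial sense (secured because the C5 stereocenter is remote, and any ring-antipodal product is a separable diastereomer) and suppression of dehydration to the 2-acetylbenzofuran, which the base-free medium, room temperature and prompt neutral work-up are meant to secure.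

Step 7
Reactants: 11 1-[(2R,3S)-5-[(1R)-1-{[tert-butyl(dimethyl)silyl]oxy}ethyl]-3-hydroxy-2,3-dihydro-1-benzofuran-2-yl]ethan-1-one
Product: 12 (2S,3S)-5-[(1R)-1-{[tert-butyl(dimethyl)silyl]oxy}ethyl]-2-(prop-1-en-2-yl)-2,3-dihydro-1-benzofuran-3-ol (cis)
Conditions: Cp2TiMe2 (3 equiv), toluene/THF, 65 °C, dark
Reagents that add atoms: dimethyltitanocene (Cp2TiMe2), C[Ti+2]C.[CH-]1C=CC=C1.[CH-]1C=CC=C1
Why: Petasis methylenation, in which Cp2Ti=CH2 formed thermally from Cp2TiMe2 converts the ketone into the 1,1-disubstituted alkene by [2+2] cycloaddition and cycloreversion under non-basic conditions, so the acidic C2–H is neither epimerised nor lost in elimination toward the benzofuran; it is placed before the acylation so that no ester competes and the C3 oxygen is still a poor leaving group, the excess reagent allowing for the free hydroxyl group.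

Step 8
Reactants: 12 (2S,3S)-5-[(1R)-1-{[tert-butyl(dimethyl)silyl]oxy}ethyl]-2-(prop-1-en-2-yl)-2,3-dihydro-1-benzofuran-3-ol
Product: 13 (2S,3S)-5-[(1R)-1-{[tert-butyl(dimethyl)silyl]oxy}ethyl]-2-(prop-1-en-2-yl)-2,3-dihydro-1-benzofuran-3-yl acetate
Conditions: Ac2O, pyridine, DMAP (cat.), CH2Cl2, 0 °C to rt
Reagents that add atoms: acetic anhydride, CC(=O)OC(C)=O
Why: DMAP-catalysed acylation of the secondary benzylic alcohol with retention at C3 (the C–O bond is not broken); since the carbonyl group at C2 is gone, the C2–H is no longer acidic and the acetate cannot be lost by E1cB elimination.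

Step 9
Reactants: 13 (2S,3S)-5-[(1R)-1-{[tert-butyl(dimethyl)silyl]oxy}ethyl]-2-(prop-1-en-2-yl)-2,3-dihydro-1-benzofuran-3-yl acetate
Product: 14 (2S,3S)-5-[(1R)-1-hydroxyethyl]-2-(prop-1-en-2-yl)-2,3-dihydro-1-benzofuran-3-yl acetate
Conditions: HF·pyridine, pyridine, THF, 0 °C to rt
Reagents that add atoms: none
Why: Fluoride-induced cleavage of the Si–O bond with pyridine-buffered HF removes the silyl ether chemoselectively, sparing the acetate and avoiding ionisation at the para-alkoxy benzylic carbon, so the (R) configuration is retained.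

Step 10
Reactants: 14 (2S,3S)-5-[(1R)-1-hydroxyethyl]-2-(prop-1-en-2-yl)-2,3-dihydro-1-benzofuran-3-yl acetate; 15 angelic acid [(2Z)-2-methylbut-2-enoic acid]
Product: 17 (1R)-1-[(2S,3S)-3-(acetyloxy)-2-(prop-1-en-2-yl)-2,3-dihydro-1-benzofuran-5-yl]ethyl (2Z)-2-methylbut-2-enoate, via mixed anhydride 16 (not isolated)
Conditions: 15, 2,4,6-trichlorobenzoyl chloride, Et3N, toluene, rt; then 14, toluene, 80 °C
Reagents that add atoms: none
Why: Yamaguchi esterification, in which the mixed anhydride 16 transfers the less hindered angeloyl group to the alcohol on heating without a nucleophilic catalyst, conditions known to deliver angelates without Z to E isomerisation; the carbinol C–O bond is not broken, so the (R) centre is retained.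

Step 11
Reactants: 17 (1R)-1-[(2S,3S)-3-(acetyloxy)-2-(prop-1-en-2-yl)-2,3-dihydro-1-benzofuran-5-yl]ethyl (2Z)-2-methylbut-2-enoate
Product: 19 (1R)-1-[(2S,3S)-3-(acetyloxy)-2-(3-oxoprop-1-en-2-yl)-2,3-dihydro-1-benzofuran-5-yl]ethyl (2Z)-2-methylbut-2-enoate (the target CNP0294391.4), via allylic alcohol 18 (not isolated)
Conditions: SeO2 (0.5 equiv), t-BuOOH, CH2Cl2, rt; then activated MnO2, CH2Cl2, rt
Reagents that add atoms: selenium dioxide, O=[Se]=O (oxygen carrier); tert-butyl hydroperoxide, CC(C)(C)OO (terminal oxygen source)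
Why: Riley-type allylic oxidation in its catalytic form, in which SeO2 undergoes an ene reaction and [2,3]-sigmatropic shift at the isopropenyl group, the most electron-rich alkene (the conjugated angelate is far less reactive), to give allylic alcohol 18, which MnO2 oxidises chemoselectively to the enal; this group is made last because the 2-substituted acrolein next to the aryloxy-bearing C2 is sensitive to nucleophiles and base.

**Compound list**

1 | 5-acetyl-2-hydroxybenzaldehyde (5-acetylsalicylaldehyde) | CC(=O)c1ccc(O)c(C=O)c1 | starting material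
2 | 3-chloro-2-methylprop-1-ene (methallyl chloride) | C=C(C)CCl | starting material
3 | 5-acetyl-2-[(2-methylprop-2-en-1-yl)oxy]benzaldehyde | CC(=O)c1ccc(OCC(C)=C)c(C=O)c1 | intermediate
4 | 1-{3-(dimethoxymethyl)-4-[(2-methylprop-2-en-1-yl)oxy]phenyl}ethan-1-one | CC(=O)c1ccc(OCC(C)=C)c(C(OC)OC)c1 | intermediate
5 | (1R)-1-{3-(dimethoxymethyl)-4-[(2-methylprop-2-en-1-yl)oxy]phenyl}ethan-1-ol | C[C@@H](O)c1ccc(OCC(C)=C)c(C(OC)OC)c1 | intermediate
6 | tert-butyl{(1R)-1-[3-(dimethoxymethyl)-4-[(2-methylprop-2-en-1-yl)oxy]phenyl]ethoxy}dimethylsilane | C[C@@H](O[Si](C)(C)C(C)(C)C)c1ccc(OCC(C)=C)c(C(OC)OC)c1 | intermediate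
7 | ozonide of 6 (not isolated): tert-butyl{(1R)-1-[3-(dimethoxymethyl)-4-[(3-methyl-1,2,4-trioxolan-3-yl)methoxy]phenyl]ethoxy}dimethylsilane, both configurations at the trioxolane carbon | CC1(COc2ccc(cc2C(OC)OC)[C@@H](C)O[Si](C)(C)C(C)(C)C)OOCO1 | intermediate
8 | keto acetal (not isolated): 1-{4-[(1R)-1-{[tert-butyl(dimethyl)silyl]oxy}ethyl]-2-(dimethoxymethyl)phenoxy}propan-2-one | CC(=O)COc1ccc(cc1C(OC)OC)[C@@H](C)O[Si](C)(C)C(C)(C)C | intermediate
9 | 5-[(1R)-1-{[tert-butyl(dimethyl)silyl]oxy}ethyl]-2-(2-oxopropoxy)benzaldehyde (key-step precursor) | CC(=O)COc1ccc(cc1C=O)[C@@H](C)O[Si](C)(C)C(C)(C)C | intermediate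
10 | enamine (not isolated): (2R)-1-[(1E)-1-{4-[(1R)-1-{[tert-butyl(dimethyl)silyl]oxy}ethyl]-2-formylphenoxy}prop-1-en-2-yl]pyrrolidine-2-carboxylic acid | OC(=O)[C@H]1CCCN1/C(C)=C/Oc1ccc(cc1C=O)[C@@H](C)O[Si](C)(C)C(C)(C)C | intermediate
11 | 1-[(2R,3S)-5-[(1R)-1-{[tert-butyl(dimethyl)silyl]oxy}ethyl]-3-hydroxy-2,3-dihydro-1-benzofuran-2-yl]ethan-1-one (cis; key-step product) | CC(=O)[C@@H]1Oc2ccc(cc2[C@@H]1O)[C@@H](C)O[Si](C)(C)C(C)(C)C | intermediate
12 | (2S,3S)-5-[(1R)-1-{[tert-butyl(dimethyl)silyl]oxy}ethyl]-2-(prop-1-en-2-yl)-2,3-dihydro-1-benzofuran-3-ol (cis) | C=C(C)[C@@H]1Oc2ccc(cc2[C@@H]1O)[C@@H](C)O[Si](C)(C)C(C)(C)C | intermediate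
13 | (2S,3S)-5-[(1R)-1-{[tert-butyl(dimethyl)silyl]oxy}ethyl]-2-(prop-1-en-2-yl)-2,3-dihydro-1-benzofuran-3-yl acetate | C=C(C)[C@@H]1Oc2ccc(cc2[C@@H]1OC(C)=O)[C@@H](C)O[Si](C)(C)C(C)(C)C | intermediate
14 | (2S,3S)-5-[(1R)-1-hydroxyethyl]-2-(prop-1-en-2-yl)-2,3-dihydro-1-benzofuran-3-yl acetate | C=C(C)[C@@H]1Oc2ccc(cc2[C@@H]1OC(C)=O)[C@@H](C)O | intermediate
15 | angelic acid, (2Z)-2-methylbut-2-enoic acid | C/C=C(/C)C(=O)O | starting material
16 | mixed anhydride (not isolated): (2Z)-2-methylbut-2-enoic 2,4,6-trichlorobenzoic anhydride | C/C=C(/C)C(=O)OC(=O)c1c(Cl)cc(Cl)cc1Cl | intermediate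
17 | (1R)-1-[(2S,3S)-3-(acetyloxy)-2-(prop-1-en-2-yl)-2,3-dihydro-1-benzofuran-5-yl]ethyl (2Z)-2-methylbut-2-enoate | C=C(C)[C@@H]1Oc2ccc([C@@H](C)OC(=O)/C(C)=C\C)cc2[C@@H]1OC(C)=O | intermediate
18 | allylic alcohol (not isolated): (1R)-1-[(2S,3S)-3-(acetyloxy)-2-(3-hydroxyprop-1-en-2-yl)-2,3-dihydro-1-benzofuran-5-yl]ethyl (2Z)-2-methylbut-2-enoate | C=C(CO)[C@@H]1Oc2ccc([C@@H](C)OC(=O)/C(C)=C\C)cc2[C@@H]1OC(C)=O | intermediate
19 | (1R)-1-[(2S,3S)-3-(acetyloxy)-2-(3-oxoprop-1-en-2-yl)-2,3-dihydro-1-benzofuran-5-yl]ethyl (2Z)-2-methylbut-2-enoate (CNP0294391.4) | C=C(C=O)[C@@H]1Oc2ccc([C@@H](C)OC(=O)/C(C)=C\C)cc2[C@@H]1OC(C)=O | target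

**Step count and risks**

Total step count: 11 (the one-pot sequences of steps 5, 10 and 11 each count as one step).
Longest linear sequence: 11 steps, from 1 to 19; 2 and 15 are used as purchased.

The three steps most likely to fail:

1. Step 6 (key step). What may go wrong is incomplete facial control at the enamine, so that the ring-antipodal cis isomer and some trans isomer form, and amine-promoted loss of water from the aldol toward the aromatic 2-acetylbenzofuran during long reaction times or work-up. As a fallback, setting out from 9, the same C2–C3 bond would be closed through the enolate generated with TiCl4 and i-Pr2NEt (CH2Cl2, −78 °C, protonation at −78 °C). The metal-bridged closed transition state again places the acyl and the hydroxyl group cis, and the O–TiCl3 aldolate should not dehydrate in the cold. The ring configuration is then no longer catalyst-controlled, so 11 would form together with its ring-antipodal cis diastereomer 1-[(2S,3R)-5-[(1R)-1-{[tert-butyl(dimethyl)silyl]oxy}ethyl]-3-hydroxy-2,3-dihydro-1-benzofuran-2-yl]ethan-1-one F1. The two would be separated by chromatography, which is possible because the C5 side chain is a single enantiomer, and the route is rejoined at 11.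

2. Step 11. What may go wrong is the ene reaction engaging the allylic methyl groups of the angelate or the C2–H instead of the isopropenyl methyl group, selenium- or acid-induced Z to E isomerisation of the angelate, and ionisation of the para-alkoxy benzylic ester. As a fallback, the order of the end game would be changed so that the allylic oxidation precedes the angelate. Setting out from 13, SeO2/t-BuOOH would give the allylic alcohol (2S,3S)-5-[(1R)-1-{[tert-butyl(dimethyl)silyl]oxy}ethyl]-2-(3-hydroxyprop-1-en-2-yl)-2,3-dihydro-1-benzofuran-3-yl acetate F2, and MnO2 would give the enal (2S,3S)-5-[(1R)-1-{[tert-butyl(dimethyl)silyl]oxy}ethyl]-2-(3-oxoprop-1-en-2-yl)-2,3-dihydro-1-benzofuran-3-yl acetate F3. HF·pyridine would then free the carbinol to give (2S,3S)-5-[(1R)-1-hydroxyethyl]-2-(3-oxoprop-1-en-2-yl)-2,3-dihydro-1-benzofuran-3-yl acetate F4. This alcohol would be esterified with the preformed mixed anhydride 16 (toluene, 80 °C, after filtering off the triethylammonium chloride so that the enal meets no free amine), which returns to the route at the target 19.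

3. Step 7. What may go wrong is retro-aldol opening or thermal dehydration of the titanium-bound β-hydroxy ketone at 65 °C, or epimerisation at C2 before the carbonyl group is consumed. As a fallback, a Peterson olefination in two cold stages would be used. Setting out from 11, the reagent from Me3SiCH2Li and CeCl3 (THF, −78 °C), which is too weakly basic to enolise the ketone, would add to the carbonyl group to give the β-hydroxysilane (2R,3S)-5-[(1R)-1-{[tert-butyl(dimethyl)silyl]oxy}ethyl]-2-[2-hydroxy-1-(trimethylsilyl)propan-2-yl]-2,3-dihydro-1-benzofuran-3-ol F5 (both configurations at the new carbinol carbon). KH (THF, 0 °C) would then induce syn-elimination of the silanolate to give 12, where the route is rejoined.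

**Further compounds**

F1 | step 6 | 1-[(2S,3R)-5-[(1R)-1-{[tert-butyl(dimethyl)silyl]oxy}ethyl]-3-hydroxy-2,3-dihydro-1-benzofuran-2-yl]ethan-1-one | CC(=O)[C@H]1Oc2ccc(cc2[C@H]1O)[C@@H](C)O[Si](C)(C)C(C)(C)C
F2 | step 11 | (2S,3S)-5-[(1R)-1-{[tert-butyl(dimethyl)silyl]oxy}ethyl]-2-(3-hydroxyprop-1-en-2-yl)-2,3-dihydro-1-benzofuran-3-yl acetate | C=C(CO)[C@@H]1Oc2ccc(cc2[C@@H]1OC(C)=O)[C@@H](C)O[Si](C)(C)C(C)(C)C
F3 | step 11 | (2S,3S)-5-[(1R)-1-{[tert-butyl(dimethyl)silyl]oxy}ethyl]-2-(3-oxoprop-1-en-2-yl)-2,3-dihydro-1-benzofuran-3-yl acetate | C=C(C=O)[C@@H]1Oc2ccc(cc2[C@@H]1OC(C)=O)[C@@H](C)O[Si](C)(C)C(C)(C)C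
F4 | step 11 | (2S,3S)-5-[(1R)-1-hydroxyethyl]-2-(3-oxoprop-1-en-2-yl)-2,3-dihydro-1-benzofuran-3-yl acetate | C=C(C=O)[C@@H]1Oc2ccc(cc2[C@@H]1OC(C)=O)[C@@H](C)O
F5 | step 7 | (2R,3S)-5-[(1R)-1-{[tert-butyl(dimethyl)silyl]oxy}ethyl]-2-[2-hydroxy-1-(trimethylsilyl)propan-2-yl]-2,3-dihydro-1-benzofuran-3-ol | C[Si](C)(C)CC(C)(O)[C@@H]1Oc2ccc(cc2[C@@H]1O)[C@@H](C)O[Si](C)(C)C(C)(C)C
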